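## Retrosynthetic overview

1. Target 26 ⇐ oxidation of the C6 allylic alcohol and bis-angeloylation of bicyclic diol 21; both esters are installed before the enone is unveiled.
2. Ring B (seven-membered) ⇐ ring-closing metathesis forming C2=C3 in diene diol 20; ring A is present from the start and ring B is closed last.
3. Key C–C bond C11–C1 ⇐ intermolecular carbonyl allylation of aldehyde 14 with a (Z)-γ-(methoxymethoxy)allyl-B(Ipc)2 reagent, setting both carbinol centres (syn, R,R).
4. C9–C10 bond, quaternary C10 and the cis C4/C9 relationship ⇐ Ireland–Claisen rearrangement of tertiary allylic isobutyrate 9.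
5. Allylic alcohol 7 ⇐ (S)-carvone (ring A) via cis-carveol, directed epoxidation and selenide-mediated epoxide-to-allylic-alcohol transposition.

Assumption and labels: both acyl groups are read as angelates [(Z)-2-methylbut-2-enoates] and the target as (4aS,6R,7R,9aR), i.e. cis ring fusion and trans diester. Atom labels used below: C1 and C11 carry the esters, C2=C3(Me), C4 and C9 are the ring-fusion carbons, C6 is the ketone, C7(Me)=C8, C10 is CMe2.

## Route

Step 1
Reactants: 1 (S)-(+)-carvone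
Product: 2 (1S,5S)-cis-carveol
Conditions: NaBH4, CeCl3·7H2O, MeOH, −20 °C
Reagents that add atoms: none
Why: Luche 1,2-reduction; axial hydride delivery gives the alcohol cis to the isopropenyl group (about 95:5), which will direct the epoxidation.

Step 2
Reactants: 2 (1S,5S)-cis-carveol
Product: 3 (1S,2S,4R,6R)-1-methyl-4-(prop-1-en-2-yl)-7-oxabicyclo[4.1.0]heptan-2-ol
Conditions: VO(acac)2 (2 mol %), t-BuOOH, CH2Cl2, 0 °C to rt
Reagents that add atoms: tert-butyl hydroperoxide, CC(C)(C)OO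
Why: hydroxyl-directed vanadium-catalysed epoxidation delivers oxygen to the ring alkene syn to OH (hence syn to the isopropenyl group) and leaves the isopropenyl alkene untouched.

Step 3
Reactants: 3 syn-epoxy alcohol
Product: 4 2-naphthylmethyl (NAP) ether of 3
Conditions: NaH, 2-(bromomethyl)naphthalene, Bu4NI (cat.), THF/DMF, 0 °C to rt
Reagents that add atoms: 2-(bromomethyl)naphthalene, BrCc1ccc2ccccc2c1
Why: Williamson etherification; the syn epoxide cannot undergo Payne rearrangement (no backside access), and the NAP ether tolerates the later base, hydride and Lewis-acid steps and is removed oxidatively at the end.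

Step 4
Reactants: 4 NAP-protected epoxide
Product: 5 hydroxy selenide (SePh at C8 trans to the tertiary C7 hydroxyl)
Conditions: (PhSe)2, NaBH4, EtOH, rt to reflux
Reagents that add atoms: diphenyl diselenide, c1ccc(cc1)[Se][Se]c1ccccc1
Why: SN2 trans-diaxial opening of the trisubstituted epoxide by benzeneselenolate at the secondary carbon, through a chair with the ONAP and isopropenyl groups equatorial, leaves the tertiary C7–O bond (cis to the isopropenyl group) untouched.

Step 5
Reactants: 5 hydroxy selenide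
Product: 7 (1R,4R,6S)-1-methyl-6-(naphthalen-2-ylmethoxy)-4-(prop-1-en-2-yl)cyclohex-2-en-1-ol, via selenoxide 6 (not isolated)
Conditions: 30% H2O2, pyridine, THF, 0 °C to rt
Reagents that add atoms: none
Why: selenoxide syn-elimination (Sharpless-type epoxide-to-allylic-alcohol transposition) can only take a C9 hydrogen because C7 is fully substituted, giving the C8=C9 alkene.

Step 6
Reactants: 7 tertiary allylic alcohol; 8 isobutyryl chloride
Product: 9 (1R,4R,6S)-1-methyl-6-(naphthalen-2-ylmethoxy)-4-(prop-1-en-2-yl)cyclohex-2-en-1-yl 2-methylpropanoate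
Conditions: n-BuLi, THF, −78 °C; then 8, −78 to 0 °C
Reagents that add atoms: none
Why: O-acylation after deprotonation with n-BuLi esterifies the hindered tertiary allylic alcohol without ionising it; no stereocentre changes.

Step 7
Reactants: 9 tertiary allylic isobutyrate
Product: 12 2-methyl-2-[(1S,4S,6R)-3-methyl-4-(naphthalen-2-ylmethoxy)-6-(prop-1-en-2-yl)cyclohex-2-en-1-yl]propanoic acid, via silyl ketene acetal 10 (not isolated), via trimethylsilyl ester 11 (not isolated)
Conditions: LiN(i-Pr)2, Me3SiCl/Et3N, THF, −78 °C to 65 °C; then 1 M HCl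
Reagents that add atoms: none
Why: Ireland–Claisen [3,3] rearrangement; suprafacial transfer from the C7–O bond (cis to isopropenyl) forms the C9–C10 bond on the same face, fixing the cis C4/C9 relationship and the quaternary C10 and placing the alkene at C7=C8.

Step 8
Reactants: 12 carboxylic acid
Product: 13 2-methyl-2-[(1S,4S,6R)-3-methyl-4-(naphthalen-2-ylmethoxy)-6-(prop-1-en-2-yl)cyclohex-2-en-1-yl]propan-1-ol
Conditions: LiAlH4, THF, 0 °C to reflux
Reagents that add atoms: none
Why: hydride reduction of the neopentyl acid to the primary alcohol; ethers and alkenes are inert and no stereocentre is touched.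

Step 9
Reactants: 13 neopentyl alcohol
Product: 14 2-methyl-2-[(1S,4S,6R)-3-methyl-4-(naphthalen-2-ylmethoxy)-6-(prop-1-en-2-yl)cyclohex-2-en-1-yl]propanal
Conditions: Dess–Martin periodinane, NaHCO3, CH2Cl2, 0 °C to rt
Reagents that add atoms: none
Why: Dess–Martin oxidation gives a non-enolisable α-quaternary aldehyde that cannot epimerise.

Step 10
Reactants: 15 allyl alcohol
Product: 16 allyl methoxymethyl ether
Conditions: MOMCl, i-Pr2NEt, CH2Cl2, 0 °C to rt
Reagents that add atoms: chloromethyl methyl ether, COCCl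
Why: O-alkylation (MOM protection) gives the allyl ether whose acetal oxygen directs (Z)-selective γ-metalation in the next step.

Step 11
Reactants: 14 aldehyde; 16 allyl methoxymethyl ether
Product: 19 (3R,4R)-3-(methoxymethoxy)-5-methyl-5-[(1S,4S,6R)-3-methyl-4-(naphthalen-2-ylmethoxy)-6-(prop-1-en-2-yl)cyclohex-2-en-1-yl]hex-1-en-4-ol, via allylborane 17 (not isolated), via borinate 18 (not isolated)
Conditions: 16, s-BuLi, THF, −78 °C; (−)-Ipc2BOMe; BF3·OEt2; then 14, −78 to −20 °C; NaOH, 30% H2O2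
Reagents that add atoms: none
Why: Brown γ-alkoxyallylboration (intermolecular carbonyl allylation, the key fragment union); the (Z)-reagent reacts through a closed chair transition state to give the syn (threo) pair, and the Ipc groups from (+)-α-pinene select the aldehyde face that gives R at C11 and R at C1.

Step 12
Reactants: 19 mono-MOM diene
Product: 20 (3R,4R)-5-methyl-5-[(1S,4S,6R)-3-methyl-4-(naphthalen-2-ylmethoxy)-6-(prop-1-en-2-yl)cyclohex-2-en-1-yl]hex-1-ene-3,4-diol
Conditions: ZnBr2, n-PrSH, CH2Cl2, 0 °C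
Reagents that add atoms: none
Why: Lewis acid/thiol acetal cleavage removes the MOM group (the thiol traps the methoxymethyl unit so no cyclic formal forms) and leaves the NAP ether and alkenes alone.

Step 13
Reactants: 20 diene diol
Product: 21 (2S,4aS,6R,7R,9aR)-3,5,5,9-tetramethyl-2-(naphthalen-2-ylmethoxy)-2,4a,5,6,7,9a-hexahydro-1H-benzo[7]annulene-6,7-diol
Conditions: second-generation Grubbs catalyst (10 mol %), 1,4-benzoquinone (20 mol %), toluene (2 mM), 80 °C
Reagents that add atoms: none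
Why: ring-closing metathesis of the vinyl and isopropenyl groups forms the trisubstituted C2=C3 alkene of ring B, helped by the gem-dimethyl group and the cis arrangement on ring A; all stereocentres are already set.

Step 14
Reactants: 22 angelic acid (two molecules)
Product: 23 angelic anhydride
Conditions: DCC (0.5 equiv relative to 22), CH2Cl2, 0 °C to rt
Reagents that add atoms: angelic acid (second molecule of 22), C/C=C(/C)C(=O)O
Why: carbodiimide dehydration couples two molecules of angelic acid through the O-acylisourea under neutral conditions, giving the symmetric anhydride without Z-to-E isomerisation.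

Step 15
Reactants: 21 bicyclic diol; 23 angelic anhydride
Product: 24 (2S,4aS,6R,7R,9aR)-3,5,5,9-tetramethyl-2-(naphthalen-2-ylmethoxy)-2,4a,5,6,7,9a-hexahydro-1H-benzo[7]annulene-6,7-diyl bis[(2Z)-2-methylbut-2-enoate]
Conditions: LiN(SiMe3)2 (2.2 equiv), THF, −78 °C; then 23 (3 equiv), −78 to 0 °C
Reagents that add atoms: angelic anhydride (second equivalent of 23), C/C=C(/C)C(=O)OC(=O)/C(C)=C\C
Why: O-acylation of the dilithium alkoxide at low temperature, with no nucleophilic amine catalyst, esterifies both hindered secondary hydroxyls (one anhydride molecule per hydroxyl) with retention at C1 and C11 and without angelate-to-tiglate isomerisation.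

Step 16
Reactants: 24 bis-angelate NAP ether
Product: 25 (2S,4aS,6R,7R,9aR)-2-hydroxy-3,5,5,9-tetramethyl-2,4a,5,6,7,9a-hexahydro-1H-benzo[7]annulene-6,7-diyl bis[(2Z)-2-methylbut-2-enoate]
Conditions: DDQ, CH2Cl2/pH 7 buffer (10:1), 0 °C to rt
Reagents that add atoms: none
Why: oxidative cleavage of the 2-naphthylmethyl ether (benzylic hydride abstraction, then hydrolysis) frees the allylic C6 alcohol without touching the esters.

Step 17
Reactants: 25 allylic alcohol
Product: 26 (4aS,6R,7R,9aR)-3,5,5,9-tetramethyl-2-oxo-2,4a,5,6,7,9a-hexahydro-1H-benzo[7]annulene-6,7-diyl bis[(2Z)-2-methylbut-2-enoate]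
Conditions: Dess–Martin periodinane, NaHCO3, CH2Cl2, 0 °C to rt
Reagents that add atoms: none
Why: buffered Dess–Martin oxidation of the allylic alcohol gives the conjugated enone under neutral conditions that leave C9 and the angelates untouched.

## Compound list

1 | (S)-(+)-carvone, (5S)-2-methyl-5-(prop-1-en-2-yl)cyclohex-2-en-1-one | CC1=CC[C@@H](CC1=O)C(C)=C | starting material
2 | (1S,5S)-cis-carveol (OH cis to isopropenyl) | C1C=C(C)[C@@H](O)C[C@H]1C(C)=C | intermediate
3 | (1S,2S,4R,6R)-1-methyl-4-(prop-1-en-2-yl)-7-oxabicyclo[4.1.0]heptan-2-ol (epoxide O, OH and isopropenyl on one face) | C1[C@H]2O[C@@]2(C)[C@@H](O)C[C@H]1C(C)=C | intermediate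
4 | 2-naphthylmethyl ether of 3: 1-methyl-2-(naphthalen-2-ylmethoxy)-4-(prop-1-en-2-yl)-7-oxabicyclo[4.1.0]heptane, epoxide O, ONAP and isopropenyl all cis | C1[C@H]2O[C@@]2(C)[C@@H](OCc3ccc4ccccc4c3)C[C@H]1C(C)=C | intermediate
5 | 1-methyl-6-(naphthalen-2-ylmethoxy)-2-(phenylselanyl)-4-(prop-1-en-2-yl)cyclohexan-1-ol; OH, ONAP and isopropenyl cis, SePh trans to OH | C1[C@H]([Se]c2ccccc2)[C@](O)(C)[C@@H](OCc3ccc4ccccc4c3)C[C@H]1C(C)=C | intermediate
6 | selenoxide of 5 (formed in the flask) | C1[C@H]([Se](=O)c2ccccc2)[C@](O)(C)[C@@H](OCc3ccc4ccccc4c3)C[C@H]1C(C)=C | intermediate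
7 | (1R,4R,6S)-1-methyl-6-(naphthalen-2-ylmethoxy)-4-(prop-1-en-2-yl)cyclohex-2-en-1-ol (OH, ONAP and isopropenyl all cis) | C1=C[C@](O)(C)[C@@H](OCc2ccc3ccccc3c2)C[C@H]1C(C)=C | intermediate
8 | isobutyryl chloride (2-methylpropanoyl chloride) | CC(C)C(Cl)=O | starting material
9 | isobutyrate of 7 | C1=C[C@](OC(=O)C(C)C)(C)[C@@H](OCc2ccc3ccccc3c2)C[C@H]1C(C)=C | intermediate
10 | trimethylsilyl ketene acetal of 9 (formed in the flask) | C1=C[C@](OC(O[Si](C)(C)C)=C(C)C)(C)[C@@H](OCc2ccc3ccccc3c2)C[C@H]1C(C)=C | intermediate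
11 | trimethylsilyl ester of 12 (formed in the flask) | C[Si](C)(C)OC(=O)C(C)(C)[C@H]1C=C(C)[C@@H](OCc2ccc3ccccc3c2)C[C@H]1C(C)=C | intermediate
12 | 2-methyl-2-[(1S,4S,6R)-3-methyl-4-(naphthalen-2-ylmethoxy)-6-(prop-1-en-2-yl)cyclohex-2-en-1-yl]propanoic acid (ring substituents at C1, C4, C6 all cis) | OC(=O)C(C)(C)[C@H]1C=C(C)[C@@H](OCc2ccc3ccccc3c2)C[C@H]1C(C)=C | intermediate
13 | corresponding propan-1-ol | OCC(C)(C)[C@H]1C=C(C)[C@@H](OCc2ccc3ccccc3c2)C[C@H]1C(C)=C | intermediate
14 | corresponding propanal | O=CC(C)(C)[C@H]1C=C(C)[C@@H](OCc2ccc3ccccc3c2)C[C@H]1C(C)=C | intermediate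
15 | allyl alcohol | C=CCO | starting material
16 | allyl methoxymethyl ether, 3-(methoxymethoxy)prop-1-ene | C=CCOCOC | intermediate
17 | [(Z)-3-(methoxymethoxy)allyl]bis(isopinocampheyl)borane, Ipc from (+)-α-pinene (formed in the flask) | COCO/C=C\CB([C@H]1[C@H](C)[C@H]2C[C@@H](C1)C2(C)C)[C@H]1[C@H](C)[C@H]2C[C@@H](C1)C2(C)C | intermediate
18 | bis(isopinocampheyl)borinate of 19 (formed in the flask) | C=C[C@@H](OCOC)[C@H](OB([C@H]4[C@H](C)[C@H]5C[C@@H](C4)C5(C)C)[C@H]6[C@H](C)[C@H]7C[C@@H](C6)C7(C)C)C(C)(C)[C@H]1C=C(C)[C@@H](OCc2ccc3ccccc3c2)C[C@H]1C(C)=C | intermediate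
19 | (3R,4R)-3-(methoxymethoxy)-5-methyl-5-[(1S,4S,6R)-3-methyl-4-(naphthalen-2-ylmethoxy)-6-(prop-1-en-2-yl)cyclohex-2-en-1-yl]hex-1-en-4-ol | C=C[C@@H](OCOC)[C@H](O)C(C)(C)[C@H]1C=C(C)[C@@H](OCc2ccc3ccccc3c2)C[C@H]1C(C)=C | intermediate
20 | (3R,4R)-5-methyl-5-[(1S,4S,6R)-3-methyl-4-(naphthalen-2-ylmethoxy)-6-(prop-1-en-2-yl)cyclohex-2-en-1-yl]hex-1-ene-3,4-diol | C=C[C@@H](O)[C@H](O)C(C)(C)[C@H]1C=C(C)[C@@H](OCc2ccc3ccccc3c2)C[C@H]1C(C)=C | intermediate
21 | (2S,4aS,6R,7R,9aR)-3,5,5,9-tetramethyl-2-(naphthalen-2-ylmethoxy)-2,4a,5,6,7,9a-hexahydro-1H-benzo[7]annulene-6,7-diol | O[C@@H]1C=C(C)[C@@H]2C[C@H](OCc3ccc4ccccc4c3)C(C)=C[C@@H]2C(C)(C)[C@H]1O | intermediate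
22 | angelic acid, (Z)-2-methylbut-2-enoic acid | C/C=C(/C)C(=O)O | starting material
23 | angelic anhydride, (Z)-2-methylbut-2-enoic anhydride | C/C=C(/C)C(=O)OC(=O)/C(C)=C\C | intermediate
24 | bis-angelate of 21 | C/C=C(/C)C(=O)O[C@@H]1C=C(C)[C@@H]2C[C@H](OCc3ccc4ccccc4c3)C(C)=C[C@@H]2C(C)(C)[C@H]1OC(=O)/C(C)=C\C | intermediate
25 | (2S,4aS,6R,7R,9aR)-2-hydroxy-3,5,5,9-tetramethyl-2,4a,5,6,7,9a-hexahydro-1H-benzo[7]annulene-6,7-diyl bis[(2Z)-2-methylbut-2-enoate] | C/C=C(/C)C(=O)O[C@@H]1C=C(C)[C@@H]2C[C@H](O)C(C)=C[C@@H]2C(C)(C)[C@H]1OC(=O)/C(C)=C\C | intermediate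
26 | (4aS,6R,7R,9aR)-3,5,5,9-tetramethyl-2-oxo-2,4a,5,6,7,9a-hexahydro-1H-benzo[7]annulene-6,7-diyl bis[(2Z)-2-methylbut-2-enoate] (CNP0361763.1) | C/C=C(/C)C(=O)O[C@@H]1C=C(C)[C@@H]2CC(=O)C(C)=C[C@@H]2C(C)(C)[C@H]1OC(=O)/C(C)=C\C | target

## Step count and risks

Total step count: 17. Longest linear sequence: 15 (steps 1–9, 11–13, 15–17 from (S)-carvone).

**Step 7 (Ireland–Claisen of a hindered tertiary ester).** The risk is ionisation of the ester or a sluggish rearrangement next to the cis isopropenyl group. The fallback sets out from 7 and comes back at 13. Alcohol 7 is heated with triethyl orthoacetate and catalytic propionic acid (140 °C); the Johnson–Claisen rearrangement, with the same suprafacial delivery, gives the ethyl acetate-type ester F1. Two enolate methylations follow (LiN(i-Pr)2, MeI, THF, −78 °C; then LiN(i-Pr)2, DMPU, MeI), passing through the α-methyl ester F2 to the α,α-dimethyl ester F3. LiAlH4 reduction of F3 gives alcohol 13.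

**Step 11 (alkoxyallylboration of the α-quaternary aldehyde).** The risk is slow addition or eroded reagent control. The fallback sets out from 14 and comes back at 20; it replaces the allylboration by an auxiliary-controlled glycolate aldol and builds the vinyl group afterwards. (S)-4-Benzyl-3-[(4-methoxybenzyloxy)acetyl]oxazolidin-2-one is enolised (Bu2BOTf, Et3N, CH2Cl2, −78 to 0 °C) and added to 14 to give the syn aldol imide F4, with S at C1 and R at C11. Silylation (Et3SiOTf, 2,6-lutidine) gives the triethylsilyl ether F5. LiBH4 (THF/MeOH) releases the auxiliary and gives the primary alcohol F6. Dess–Martin oxidation gives the α-alkoxy aldehyde F7, and Wittig methylenation (Ph3P=CH2, THF, −78 to 0 °C) gives the vinyl compound F8. AcOH/THF/H2O removes the silyl group to give the hydroxy PMB ether F9. (NH4)2Ce(NO3)6 in MeCN/H2O at 0 °C then cleaves the PMB ether faster than the 2-naphthylmethyl ether, giving diene diol 20.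

**Step 15 (double angeloylation of a hindered trans-diol).** The risk is incomplete acylation at the neopentyl C11 hydroxyl or Z-to-E isomerisation. The fallback sets out from 21 and comes back at 24; it builds the angelate double bonds on the substrate instead of transferring them. Both hydroxyls are esterified with 2-[bis(2,2,2-trifluoroethoxy)phosphoryl]propanoic acid (DCC, DMAP, CH2Cl2) to give the bis(phosphonopropionate) F10. A double Still–Gennari olefination with acetaldehyde (KN(SiMe3)2, 18-crown-6, THF, −78 °C) then forms both (Z)-2-methylbut-2-enoates and gives 24.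

## Further compounds

F1 | step 7 | ethyl 2-[3-methyl-4-(naphthalen-2-ylmethoxy)-6-(prop-1-en-2-yl)cyclohex-2-en-1-yl]acetate (ring substituents all cis) | CCOC(=O)C[C@H]1C=C(C)[C@@H](OCc2ccc3ccccc3c2)C[C@H]1C(C)=C
F2 | step 7 | ethyl 2-[3-methyl-4-(naphthalen-2-ylmethoxy)-6-(prop-1-en-2-yl)cyclohex-2-en-1-yl]propanoate (epimers at the side-chain carbon) | CCOC(=O)C(C)[C@H]1C=C(C)[C@@H](OCc2ccc3ccccc3c2)C[C@H]1C(C)=C
F3 | step 7 | ethyl 2-methyl-2-[3-methyl-4-(naphthalen-2-ylmethoxy)-6-(prop-1-en-2-yl)cyclohex-2-en-1-yl]propanoate | CCOC(=O)C(C)(C)[C@H]1C=C(C)[C@@H](OCc2ccc3ccccc3c2)C[C@H]1C(C)=C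
F4 | step 11 | (2S,3R) syn-glycolate aldol imide of 14 with the (S)-4-benzyloxazolidinone auxiliary | O=C1OC[C@H](Cc2ccccc2)N1C(=O)[C@@H](OCc2ccc(OC)cc2)[C@H](O)C(C)(C)[C@H]3C=C(C)[C@@H](OCc4ccc5ccccc5c4)C[C@H]3C(C)=C
F5 | step 11 | triethylsilyl ether of F4 | O=C1OC[C@H](Cc2ccccc2)N1C(=O)[C@@H](OCc2ccc(OC)cc2)[C@H](O[Si](CC)(CC)CC)C(C)(C)[C@H]3C=C(C)[C@@H](OCc4ccc5ccccc5c4)C[C@H]3C(C)=C
F6 | step 11 | primary alcohol from reductive removal of the auxiliary | OC[C@@H](OCc2ccc(OC)cc2)[C@H](O[Si](CC)(CC)CC)C(C)(C)[C@H]3C=C(C)[C@@H](OCc4ccc5ccccc5c4)C[C@H]3C(C)=C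
F7 | step 11 | α-(4-methoxybenzyloxy) aldehyde | O=C[C@@H](OCc2ccc(OC)cc2)[C@H](O[Si](CC)(CC)CC)C(C)(C)[C@H]3C=C(C)[C@@H](OCc4ccc5ccccc5c4)C[C@H]3C(C)=C
F8 | step 11 | vinyl compound with C1–OPMB and C11–OSiEt3 | C=C[C@@H](OCc2ccc(OC)cc2)[C@H](O[Si](CC)(CC)CC)C(C)(C)[C@H]3C=C(C)[C@@H](OCc4ccc5ccccc5c4)C[C@H]3C(C)=C
F9 | step 11 | vinyl compound with C1–OPMB and free C11–OH | C=C[C@@H](OCc2ccc(OC)cc2)[C@H](O)C(C)(C)[C@H]3C=C(C)[C@@H](OCc4ccc5ccccc5c4)C[C@H]3C(C)=C
F10 | step 15 | bis{2-[bis(2,2,2-trifluoroethoxy)phosphoryl]propanoate} of 21 | CC(C(=O)O[C@@H]1C=C(C)[C@@H]2C[C@H](OCc3ccc4ccccc4c3)C(C)=C[C@@H]2C(C)(C)[C@H]1OC(=O)C(C)P(=O)(OCC(F)(F)F)OCC(F)(F)F)P(=O)(OCC(F)(F)F)OCC(F)(F)F
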